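(The constants used here come from no measurement.)

We decide to carry one number through this flask, the acid clock, and to spend the hand work on it.

    2 starting material → homo dimer (k1 = 0.0047 L mol⁻¹ h⁻¹)
    starting material → weak acid + target (k2 = 0.0010 h⁻¹)
    starting material + protic impurity → quenched substrate (k3 = 21 L mol⁻¹ h⁻¹)
    weak acid ⇌ conjugate base + acid, settled at all times (K4 = 1.6 × 10⁻⁶ M)
    starting material + acid → weak acid + acid + target (k5 = 570 L mol⁻¹ h⁻¹)
    weak acid → by-product carried off (k6 = 0.034 h⁻¹)

starting material 0.020 M; acid 0.200 mM; protic impurity 4.00 mM; time 15 h

- part of the starting material that has reacted at 15 h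
- pH of the solution at 15 h

- acid is the free proton; pH is minus the decimal logarithm of its molar concentration
- percentages count the starting material that a species holds: one homo dimer counts as two
- two of one species on the left: rate k times its square, two consumed each time
- run time (flask): 15 h

- With c(acid) held at its charge, the step of starting material with acid is pseudo-first-order, so its rate integrates in closed form to a decay exp(-clock × time), with a clock of 0.114 h⁻¹ and a half-life of 6.1 h.
- We drop the uncatalysed step, since its 0.0010 h⁻¹ is far slower than that clock, and we drop the dimer step, whose 1.880 × 10⁻⁴ h⁻¹ at the charge is slower still.
- The protic impurity we treat as a toll: its own decay constant, 0.420 h⁻¹ at the charge, is faster than the clock, so we book one starting material per impurity, 20.0% of the charge.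
- That gives 85.5% reacted, and the weak link is the constant c(acid): each target comes with a weak acid, which can release protons.
- To reforge it, we take the weak acid made as 0.0160 M, thinned by carry-off over an average age of 7.50 h, which leaves 0.01240 M.
- Free acid equals its charge plus conjugate base, and the balance then gives c(acid) = 2.727 × 10⁻⁴ M, so the acid clock, the rate constant of the catalysed step times this raised c(acid), becomes 0.155 h⁻¹.
- We commit to 92.2% reacted and pH 3.56, knowing that a late acid level stands here for the entire run.

The forecast gave 92% and pH 3.58, on “slight dissociation of about 0.01 M weak acid”.

The flask gives 91.7% reacted at pH 3.58. At 15.0 h this flask holds acid at 132% of its own charge, and its conjugate base, at 6.39 × 10⁻⁵ M, stands for the protons above that charge. Now take the neighbour flask, the same one with 8.0 × 10⁻⁴ M of acid. The same balance gives c(acid) = 0.824 mM, and the clock runs at 0.470 h⁻¹, whose decay, with no toll booked, leaves 0.0871% of the charge; that neighbour flask holds 0.045% of its starting material at 15.0 h.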